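**Retrosynthetic overview**
1. Target 30 ⇒ alkene 28 (oxirane closed last, through a bromohydrin) ⇒ ketone 27 (C10 carbinol by methyl addition).
2. 27 ⇒ acyclic bis-epoxy (Z)-silyl enol ether 25 (oxepane and cyclohexane close together in one epoxonium cascade) ⇒ enone 24 ⇒ phosphonate 23 + aldehyde 18 (Horner–Wadsworth–Emmons).
3. 18 ⇒ Claisen rearrangement of the vinyl ether of allylic alcohol 16 (chirality transfer from C16 to C14) ⇒ enone 15.
4. Key disconnection C18–C19: 15 ⇒ ketone-tethered cycloheptadienone 13; the ketone carbon, as a SmI2 ketyl, is joined to the enone β-carbon, closing the cyclopentanol and fixing the cis ring fusion and C19.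
5. 13 ⇒ one-carbon ring expansion of the asymmetric conjugate adduct of dienone 4 with a masked ketone homoenolate (zinc reagent 7). Ring order: six-membered carbocycle → seven-membered ring → cyclopentane → oxepane + cyclohexane → oxirane.

Numbering used below (squalene-type): C2 = CMe2 and C3 = CHOH of the oxepane, C6 = angular C–Me, C7 = O–CH, C10 = C(Me)OH and C11 = linker-bearing CH of the cyclohexane, C12–C13 = linker, C14 = linker-bearing CH of the seven-membered ring, C15 (Me) and C16 = oxirane carbons, C17 = CH2, C18 and C22 = ring-fusion CH, C19 = C(Me)OH of the cyclopentane, C20 and C21 = CH2, C23 = CMe2.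
Assumption: the (S,R,R) phosphoramidite shows the same facial sense with dienone 4 as with cyclohexenone; if not, its mirror image is used.

**Step 1**
Reactants: 1 isobutyraldehyde; 2 ethyl vinyl ketone (pent-1-en-3-one)
Product: 3 2,4,4-trimethylcyclohex-2-en-1-one
Conditions: H2SO4 (cat.), PhMe, 110 °C, Dean–Stark
Reagents that add atoms: none
Why: Acid-catalysed Michael addition followed by aldol condensation (Robinson-type annulation), in which only the ethyl CH2 can close a six-membered ring; no stereocentre is formed.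

**Step 2**
Reactants: 3 2,4,4-trimethylcyclohex-2-en-1-one
Product: 4 2,4,4-trimethylcyclohexa-2,5-dien-1-one
Conditions: IBX (2 equiv), DMSO, 75 °C
Reagents that add atoms: none
Why: IBX dehydrogenation of the only saturated α,β pair gives the cross-conjugated dienone, and the quaternary carbon prevents aromatisation.

**Step 3**
Reactants: 5 2-(2-bromoethyl)-2-methyl-1,3-dioxolane
Product: 7 bis[2-(2-methyl-1,3-dioxolan-2-yl)ethyl]zinc, via Grignard reagent 6 (not isolated)
Conditions: Mg, THF, 25 °C; then Zn(OMe)2 (0.5 equiv), Et2O, 25 °C, centrifuge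
Reagents that add atoms: zinc methoxide, CO[Zn]OC
Why: Grignard formation and magnesium-to-zinc transmetalation, with the magnesium salt precipitating, give a salt-free dialkylzinc that is an acetal-masked ketone homoenolate.

**Step 4**
Reactants: 4 2,4,4-trimethylcyclohexa-2,5-dien-1-one; 7 bis[2-(2-methyl-1,3-dioxolan-2-yl)ethyl]zinc
Product: 9 trimethyl{[(3R)-4,4,6-trimethyl-3-[2-(2-methyl-1,3-dioxolan-2-yl)ethyl]cyclohexa-1,5-dien-1-yl]oxy}silane, via zinc enolate 8 (not isolated)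
Conditions: Cu(OTf)2 (2 mol %), O,O′-(S)-1,1′-binaphthyl-2,2′-diyl N,N-bis[(R)-1-phenylethyl]phosphoramidite (4 mol %), PhMe, −30 °C; then TMSOTf, Et3N, −30 → 0 °C
Reagents that add atoms: trimethylsilyl trifluoromethanesulfonate, C[Si](C)(C)OS(=O)(=O)C(F)(F)F
Why: Copper/phosphoramidite-catalysed asymmetric conjugate addition delivers the homoenolate carbon (C21) to the β-carbon of the unsubstituted enone arm (C22), the ligand setting the (R) centre, and the zinc enolate is trapped regiospecifically as the silyl enol ether.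

**Step 5**
Reactants: 9 the silyl dienol ether
Product: 10 trimethyl{[(1S,5R,6R)-2,4,4-trimethyl-5-[2-(2-methyl-1,3-dioxolan-2-yl)ethyl]bicyclo[4.1.0]hept-2-en-1-yl]oxy}silane
Conditions: Et2Zn, CH2I2, CH2Cl2, 0 °C → rt
Reagents that add atoms: diiodomethane, ICI
Why: Furukawa-modified Simmons–Smith cyclopropanation takes the electron-rich enol ether alkene, anti to the side chain, in preference to the hindered trisubstituted alkene; the two new centres are lost in step 6.

**Step 6**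
Reactants: 10 the silyloxycyclopropane
Product: 13 (5R)-2,4,4-trimethyl-5-(3-oxobutyl)cyclohepta-2,6-dien-1-one, via chloro ketone 11 (not isolated), via dioxolane dienone 12 (not isolated)
Conditions: FeCl3 (2.2 equiv), DMF, 0 °C; then NaOAc, MeOH, 65 °C; then 1 M HCl, THF, 0 °C
Reagents that add atoms: water, O
Why: Saegusa–Ito ring expansion, in which the cyclopropyloxy radical cleaves the internal bond to a ring-expanded β-keto radical that is chlorinated at C18, followed by elimination of HCl to the C17=C18 enone and acid removal of the dioxolane.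

**Step 7 (key step)**
Reactants: 13 (5R)-2,4,4-trimethyl-5-(3-oxobutyl)cyclohepta-2,6-dien-1-one
Product: 15 (3R,3aR,8aR)-3-hydroxy-3,6,8,8-tetramethyl-2,3,3a,4,8,8a-hexahydroazulen-5(1H)-one, via samarium dienolate 14 (not isolated)
Conditions: SmI2 (2.2 equiv), HMPA (8 equiv), THF, −78 °C; then sat. aq. NH4Cl
Reagents that add atoms: none
Why: SmI2 ketyl–olefin (reductive ketone–enone) cyclisation bonds the ketone carbon C19 to the enone β-carbon C18 in a 5-exo closure, the ring-bound tether forcing the cis fusion and the bulky O–Sm group lying anti to C17 (OH cis to H18), while α-protonation of the dienolate keeps the C14=C15 enone.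

**Step 8**
Reactants: 15 the hydroazulenone
Product: 16 (3R,3aR,5S,8aR)-3,6,8,8-tetramethyl-1,2,3,3a,4,5,8,8a-octahydroazulene-3,5-diol
Conditions: NaBH4, CeCl3·7H2O, MeOH, −78 °C
Reagents that add atoms: none
Why: Luche 1,2-reduction, with hydride arriving on the convex face (away from the cyclopentane and its endo methyl), places the C16 hydroxyl on the concave β face.

**Step 9**
Reactants: 16 the allylic alcohol
Product: 18 2-[(1R,3aR,5S,8aR)-1-hydroxy-1,4,4,6-tetramethyl-1,2,3,3a,4,5,8,8a-octahydroazulen-5-yl]acetaldehyde, via allyl vinyl ether 17 (not isolated)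
Conditions: butyl vinyl ether, Pd(OCOCF3)2 (5 mol %), 4,7-diphenyl-1,10-phenanthroline, Et3N, 75 °C; concentrate; then PhMe, 180 °C, sealed tube
Reagents that add atoms: butyl vinyl ether, C=COCCCC
Why: Transfer vinylation of the secondary allylic alcohol and Claisen [3,3] rearrangement form the hindered C13–C14 bond suprafacially on the face the C16–O bond occupied (β) and move the alkene to C15=C16.

**Step 10**
Reactants: 19 geranyl bromide; 20 dimethyl (2-oxopropyl)phosphonate
Product: 22 dimethyl [(5E)-6,10-dimethyl-2-oxoundeca-5,9-dien-1-yl]phosphonate, via phosphonate dianion 21 (not isolated)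
Conditions: NaH, THF, 0 °C; n-BuLi, 0 °C; then 19, 0 °C → rt
Reagents that add atoms: none
Why: γ-Alkylation of the β-keto phosphonate dianion by SN2 at the primary allylic bromide, with the alkene geometry retained.

**Step 11**
Reactants: 22 the dienyl keto phosphonate
Product: 23 dimethyl {4-[(2R,3R)-3-{2-[(2R)-3,3-dimethyloxiran-2-yl]ethyl}-3-methyloxiran-2-yl]-2-oxobutyl}phosphonate
Conditions: D-fructose-derived Shi ketone (30 mol %), Oxone (2KHSO5·KHSO4·K2SO4), K2CO3, Bu4NHSO4, Na2B4O7 buffer (pH 10.5), MeCN/dimethoxymethane/H2O, 0 °C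
Reagents that add atoms: Oxone (potassium peroxymonosulfate), [K+].[O-]S(=O)(=O)OO
Why: Shi asymmetric epoxidation of both trisubstituted alkenes, the D-fructose ketone giving the (R) configuration at each epoxide CH (C3 and C7) and (R) at C6.

**Step 12**
Reactants: 23 the bis-epoxy keto phosphonate; 18 the aldehyde
Product: 24 (4E)-1-[(2R,3R)-3-{2-[(2R)-3,3-dimethyloxiran-2-yl]ethyl}-3-methyloxiran-2-yl]-6-[(1R,3aR,5S,8aR)-1-hydroxy-1,4,4,6-tetramethyl-1,2,3,3a,4,5,8,8a-octahydroazulen-5-yl]hex-4-en-3-one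
Conditions: LiCl, i-Pr2NEt, MeCN, rt
Reagents that add atoms: none
Why: Masamune–Roush Horner–Wadsworth–Emmons olefination joins the halves as the (E)-enone (C11=C12) under conditions that leave the epoxides, the alkene and the tertiary alcohol untouched.

**Step 13**
Reactants: 24 the enone
Product: 25 {[(3Z)-1-[(2R,3R)-3-{2-[(2R)-3,3-dimethyloxiran-2-yl]ethyl}-3-methyloxiran-2-yl]-6-[(1R,3aR,5S,8aR)-1-hydroxy-1,4,4,6-tetramethyl-1,2,3,3a,4,5,8,8a-octahydroazulen-5-yl]hex-3-en-3-yl]oxy}triethylsilane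
Conditions: Et3SiH, RhCl(PPh3)3 (2 mol %), PhH, 50 °C
Reagents that add atoms: triethylsilane, CC[SiH](CC)CC
Why: Rhodium-catalysed 1,4-hydrosilylation through the s-cis enone gives the (Z)-silyl enol ether regiospecifically towards C11, which ketone enolisation could not do.

**Step 14**
Reactants: 25 the bis-epoxy silyl enol ether
Product: 27 (3R,5aR,6R,9aR)-3-hydroxy-6-{2-[(1R,3aR,5S,8aR)-1-hydroxy-1,4,4,6-tetramethyl-1,2,3,3a,4,5,8,8a-octahydroazulen-5-yl]ethyl}-2,2,5a-trimethyloctahydro-1-benzoxepin-7(2H)-one, via bis-TMS ether 26 (not isolated)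
Conditions: TMSOTf (3 equiv), 2,6-di-tert-butyl-4-methylpyridine, CH2Cl2, −78 °C; then Bu4NF, THF, 0 °C
Reagents that add atoms: none
Why: Tandem oxa-/carbacyclisation (epoxonium cascade): the internal epoxide oxygen opens the silyl-activated terminal epoxide at C2 to form the oxepane, and the enol silane carbon C11 attacks C6 with inversion through a chair, giving the trans ring fusion (C3 and C7 retained from the Shi epoxides) with the C11 side chain equatorial.

**Step 15**
Reactants: 27 the hydroxy ketone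
Product: 28 (3R,5aR,6R,7S,9aR)-6-{2-[(1R,3aR,5S,8aR)-1-hydroxy-1,4,4,6-tetramethyl-1,2,3,3a,4,5,8,8a-octahydroazulen-5-yl]ethyl}-2,2,5a,7-tetramethyldecahydro-1-benzoxepine-3,7-diol
Conditions: MeLi (6 equiv), CeCl3, THF, −78 °C
Reagents that add atoms: methyllithium, [Li]C
Why: Organocerium 1,2-addition avoids enolisation, and the syn-axial angular methyl blocks the axial path so that equatorial attack gives the axial C10 hydroxyl (7S).

**Step 16**
Reactants: 28 the alkene triol
Product: 30 the target, (3R,5aR,6R,7S,9aR)-6-{2-[(1R,3aR,5R,6R,7S,8aR)-6,7-epoxy-1-hydroxy-1,4,4,6-tetramethyldecahydroazulen-5-yl]ethyl}-2,2,5a,7-tetramethyldecahydro-1-benzoxepine-3,7-diol, via bromohydrin 29 (not isolated)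
Conditions: NBS, THF/H2O, 0 °C; then K2CO3, MeOH, rt
Reagents that add atoms: water, O
Why: Bromohydrin formation and closure: Br+ adds to the less hindered α face (anti to the C14 chain), water opens at C15 from the β face, and the alkoxide displaces bromide at C16 with inversion, giving the β-epoxide that direct peracid attack would not give.

**Compound list**
1 | isobutyraldehyde | CC(C)C=O | starting material
2 | ethyl vinyl ketone | CCC(=O)C=C | starting material
3 | 2,4,4-trimethylcyclohex-2-en-1-one | CC1=CC(C)(C)CCC1=O | intermediate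
4 | 2,4,4-trimethylcyclohexa-2,5-dien-1-one | CC1=CC(C)(C)C=CC1=O | intermediate
5 | 2-(2-bromoethyl)-2-methyl-1,3-dioxolane | CC1(CCBr)OCCO1 | starting material
6 | [2-(2-methyl-1,3-dioxolan-2-yl)ethyl]magnesium bromide | CC1(CC[Mg]Br)OCCO1 | intermediate
7 | bis[2-(2-methyl-1,3-dioxolan-2-yl)ethyl]zinc | CC1(CC[Zn]CCC2(C)OCCO2)OCCO1 | intermediate
8 | alkylzinc dienolate of the (3R) conjugate adduct | CC1(CC[Zn]OC2=C[C@@H](CCC3(C)OCCO3)C(C)(C)C=C2C)OCCO1 | intermediate
9 | trimethyl{[(3R)-4,4,6-trimethyl-3-[2-(2-methyl-1,3-dioxolan-2-yl)ethyl]cyclohexa-1,5-dien-1-yl]oxy}silane | C[Si](C)(C)OC1=C[C@@H](CCC2(C)OCCO2)C(C)(C)C=C1C | intermediate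
10 | trimethyl{[(1S,5R,6R)-2,4,4-trimethyl-5-[2-(2-methyl-1,3-dioxolan-2-yl)ethyl]bicyclo[4.1.0]hept-2-en-1-yl]oxy}silane | C[Si](C)(C)O[C@@]12C[C@@H]1[C@@H](CCC1(C)OCCO1)C(C)(C)C=C2C | intermediate
11 | (5S)-6-chloro-2,4,4-trimethyl-5-[2-(2-methyl-1,3-dioxolan-2-yl)ethyl]cyclohept-2-en-1-one (both C6 epimers) | CC1(CC[C@@H]2C(Cl)CC(=O)C(C)=CC2(C)C)OCCO1 | intermediate
12 | (5R)-2,4,4-trimethyl-5-[2-(2-methyl-1,3-dioxolan-2-yl)ethyl]cyclohepta-2,6-dien-1-one | CC1(CC[C@@H]2C=CC(=O)C(C)=CC2(C)C)OCCO1 | intermediate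
13 | (5R)-2,4,4-trimethyl-5-(3-oxobutyl)cyclohepta-2,6-dien-1-one | CC(=O)CC[C@@H]1C=CC(=O)C(C)=CC1(C)C | intermediate
14 | bis(diiodosamarium) alkoxide dienolate of 15 | CC1=CC(C)(C)[C@@H]2CC[C@@](C)(O[Sm](I)I)[C@@H]2C=C1O[Sm](I)I | intermediate
15 | (3R,3aR,8aR)-3-hydroxy-3,6,8,8-tetramethyl-2,3,3a,4,8,8a-hexahydroazulen-5(1H)-one | CC1=CC(C)(C)[C@@H]2CC[C@@](C)(O)[C@@H]2CC1=O | intermediate
16 | (3R,3aR,5S,8aR)-3,6,8,8-tetramethyl-1,2,3,3a,4,5,8,8a-octahydroazulene-3,5-diol | CC1=CC(C)(C)[C@@H]2CC[C@@](C)(O)[C@@H]2C[C@@H]1O | intermediate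
17 | (3R,3aR,5S,8aR)-5-(ethenyloxy)-3,6,8,8-tetramethyl-1,2,3,3a,4,5,8,8a-octahydroazulen-3-ol | CC1=CC(C)(C)[C@@H]2CC[C@@](C)(O)[C@@H]2C[C@@H]1OC=C | intermediate
18 | 2-[(1R,3aR,5S,8aR)-1-hydroxy-1,4,4,6-tetramethyl-1,2,3,3a,4,5,8,8a-octahydroazulen-5-yl]acetaldehyde | O=CC[C@@H]1C(C)(C)[C@@H]2CC[C@@](C)(O)[C@@H]2CC=C1C | intermediate
19 | geranyl bromide | CC(C)=CCC/C(C)=C/CBr | starting material
20 | dimethyl (2-oxopropyl)phosphonate | COP(=O)(CC(C)=O)OC | starting material
21 | sodium lithium dianion of 20 | [Na+].[Li+].COP(=O)(OC)[CH-]C(=O)[CH2-] | intermediate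
22 | dimethyl [(5E)-6,10-dimethyl-2-oxoundeca-5,9-dien-1-yl]phosphonate | COP(=O)(OC)CC(=O)CC/C=C(\C)CCC=C(C)C | intermediate
23 | dimethyl {4-[(2R,3R)-3-{2-[(2R)-3,3-dimethyloxiran-2-yl]ethyl}-3-methyloxiran-2-yl]-2-oxobutyl}phosphonate | COP(=O)(OC)CC(=O)CC[C@H]1O[C@]1(C)CC[C@H]1OC1(C)C | intermediate
24 | (4E)-enone from 23 and 18 (name as in step 12) | C(/C=C/C(=O)CC[C@H]1O[C@]1(C)CC[C@H]1OC1(C)C)[C@@H]1C(C)(C)[C@@H]2CC[C@@](C)(O)[C@@H]2CC=C1C | intermediate
25 | (3Z)-triethylsilyl enol ether of 24 (name as in step 13) | C(C/C=C(\O[Si](CC)(CC)CC)CC[C@H]1O[C@]1(C)CC[C@H]1OC1(C)C)[C@@H]1C(C)(C)[C@@H]2CC[C@@](C)(O)[C@@H]2CC=C1C | intermediate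
26 | bis(trimethylsilyl) ether (C3–O and C19–O) of 27 | CC1(C)O[C@@H]2CCC(=O)[C@H](CC[C@@H]3C(C)(C)[C@@H]4CC[C@@](C)(O[Si](C)(C)C)[C@@H]4CC=C3C)[C@@]2(C)CC[C@H]1O[Si](C)(C)C | intermediate
27 | (3R,5aR,6R,9aR)-3-hydroxy-6-{2-[(1R,3aR,5S,8aR)-1-hydroxy-1,4,4,6-tetramethyl-1,2,3,3a,4,5,8,8a-octahydroazulen-5-yl]ethyl}-2,2,5a-trimethyloctahydro-1-benzoxepin-7(2H)-one | CC1(C)O[C@@H]2CCC(=O)[C@H](CC[C@@H]3C(C)(C)[C@@H]4CC[C@@](C)(O)[C@@H]4CC=C3C)[C@@]2(C)CC[C@H]1O | intermediate
28 | (3R,5aR,6R,7S,9aR)-6-{2-[(1R,3aR,5S,8aR)-1-hydroxy-1,4,4,6-tetramethyl-1,2,3,3a,4,5,8,8a-octahydroazulen-5-yl]ethyl}-2,2,5a,7-tetramethyldecahydro-1-benzoxepine-3,7-diol | CC1(C)O[C@@H]2CC[C@](C)(O)[C@H](CC[C@@H]3C(C)(C)[C@@H]4CC[C@@](C)(O)[C@@H]4CC=C3C)[C@@]2(C)CC[C@H]1O | intermediate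
29 | (3R,5aR,6R,7S,9aR)-6-{2-[(1R,3aR,5R,6R,7R,8aR)-7-bromo-1,6-dihydroxy-1,4,4,6-tetramethyldecahydroazulen-5-yl]ethyl}-2,2,5a,7-tetramethyldecahydro-1-benzoxepine-3,7-diol | CC1(C)O[C@@H]2CC[C@](C)(O)[C@H](CC[C@@H]3C(C)(C)[C@@H]4CC[C@@](C)(O)[C@@H]4C[C@@H](Br)[C@]3(C)O)[C@@]2(C)CC[C@H]1O | intermediate
30 | (3R,5aR,6R,7S,9aR)-6-{2-[(1R,3aR,5R,6R,7S,8aR)-6,7-epoxy-1-hydroxy-1,4,4,6-tetramethyldecahydroazulen-5-yl]ethyl}-2,2,5a,7-tetramethyldecahydro-1-benzoxepine-3,7-diol | CC1(C)O[C@@H]2CC[C@](C)(O)[C@H](CC[C@@H]3C(C)(C)[C@@H]4CC[C@@](C)(O)[C@@H]4C[C@@H]4O[C@@]43C)[C@@]2(C)CC[C@H]1O | target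

**Totals**
Total step count: 16. Longest linear sequence: 13 (steps 1, 2, 4, 5, 6, 7, 8, 9, 12, 13, 14, 15, 16).

**Steps most likely to fail, with fallbacks**

Step 7. The cross-conjugated dienone is reduced by SmI2 more easily than the methyl ketone, so simple conjugate reduction, or loss of the anti preference at C19, may compete with cyclisation. The fallback makes the same C18–C19 bond from a neutral α-silyloxy radical instead of a samarium ketyl. It sets out from 13: enolisation with internal quench (LiHMDS, TBSCl, THF, −78 °C) gives the silyl enol ether F1 (either enol ether regioisomer serves). Fe(acac)3 and PhSiH3 in EtOH at 60 °C transfer a hydrogen atom to the enol ether, and the tertiary α-silyloxy radical adds 5-exo to C18, the bulky silyloxy group lying anti to C17, to give the TBS ether F2. HF·pyridine in THF removes the silyl group and the route is rejoined at 15.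

Step 14. The cascade is run on the fully assembled substrate with a trisubstituted enol silane, and oxygen trapping or a stalled monocycle may occur. The fallback moves ring closure ahead of fragment union. It sets out from 23: TBSOTf and Et3N give the phosphonate-substituted silyl enol ether F3, which is cyclised under the same TMSOTf/hindered pyridine conditions, followed by Bu4NF, to the bicyclic β-keto phosphonate F4. Olefination of F4 with aldehyde 18 (LiCl, DBU, MeCN) gives the exocyclic enone F5. Conjugate reduction with [(Ph3P)CuH]6 and DBU equilibration to the equatorial C11 epimer rejoin the route at 27.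

Step 16. The facial preference of the C15=C16 alkene in 28 is inferred, not known. If the bromonium ion forms on the β face, closure gives the α-epoxide. In that case oxygen is delivered directly to that same β face by dimethyldioxirane in acetone at 0 °C, from 28 to 30 in one operation; this makes no compound outside the list (none F0).

**Further compounds**
F1 | step 7 | (5R)-5-{3-[(tert-butyldimethylsilyl)oxy]but-3-en-1-yl}-2,4,4-trimethylcyclohepta-2,6-dien-1-one | C=C(O[Si](C)(C)C(C)(C)C)CC[C@@H]1C=CC(=O)C(C)=CC1(C)C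
F2 | step 7 | (3R,3aR,8aR)-3-[(tert-butyldimethylsilyl)oxy]-3,6,8,8-tetramethyl-2,3,3a,4,8,8a-hexahydroazulen-5(1H)-one | CC1=CC(C)(C)[C@@H]2CC[C@@](C)(O[Si](C)(C)C(C)(C)C)[C@@H]2CC1=O
F3 | step 14 | dimethyl [(1Z)-2-[(tert-butyldimethylsilyl)oxy]-4-[(2R,3R)-3-{2-[(2R)-3,3-dimethyloxiran-2-yl]ethyl}-3-methyloxiran-2-yl]but-1-en-1-yl]phosphonate | COP(=O)(OC)/C=C(\O[Si](C)(C)C(C)(C)C)CC[C@H]1O[C@]1(C)CC[C@H]1OC1(C)C
F4 | step 14 | dimethyl [(3R,5aS,6R,9aR)-3-hydroxy-2,2,5a-trimethyl-7-oxodecahydro-1-benzoxepin-6-yl]phosphonate | CC1(C)O[C@@H]2CCC(=O)[C@H](P(=O)(OC)OC)[C@@]2(C)CC[C@H]1O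
F5 | step 14 | (3R,5aR,6Z,9aR)-3-hydroxy-6-{2-[(1R,3aR,5S,8aR)-1-hydroxy-1,4,4,6-tetramethyl-1,2,3,3a,4,5,8,8a-octahydroazulen-5-yl]ethylidene}-2,2,5a-trimethyloctahydro-1-benzoxepin-7(2H)-one | CC1(C)O[C@@H]2CCC(=O)/C(=C\C[C@@H]3C(C)(C)[C@@H]4CC[C@@](C)(O)[C@@H]4CC=C3C)[C@@]2(C)CC[C@H]1O
F0 | step 16 | none | none
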